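**Retrosynthetic overview**
1. Target ⇒ bis-mesylate of a bis-diol plus oleic acid. The last operation makes the ester C–O bond with a stereospecific 1,2-indolyl shift on the C3 chain, then closes the oxirane on the C5 chain.
2. Bis-diol ⇒ bis-(R)-lactate; all four methyl groups come from MeMgBr.
3. C5–CH2 bond ⇒ light-driven nickel/photoredox arylation of methyl (R)-glycidate by the aryl bromide (key step).
4. C3–CH2 bond ⇒ Friedel–Crafts opening of the same glycidate by 5-bromoindole.
5. Ring order: indole bought intact → spirocyclopropane (forms and opens in the last step) → oxirane last. Both stereocentres are C2 of methyl (R)-glycidate, each inverted once.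

Assumption: the SMILES is read as (S) at the side-chain CH, (S) at the oxirane CH and Z at the olefin; methyl (R)-glycidate (commercial, made from L-serine) is taken as the inexpensive chiral building block.

**Step 1**
Reactants: 1 5-bromo-1H-indole; 2 methyl (2R)-oxirane-2-carboxylate
Product: 3 methyl (2R)-3-(5-bromo-1H-indol-3-yl)-2-hydroxypropanoate
Conditions: 1 (1.5 equiv), SnCl4 (1.1 equiv), CH2Cl2, −78 → −10 °C
Reagents that add atoms: none
Why: Lewis-acid Friedel–Crafts alkylation by epoxide opening (the reaction type used for indolmycenic esters), in which SnCl4 chelates the epoxy ester and indole C3 attacks the unsubstituted CH2, so C2 of 2 is untouched and stays (R).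

**Step 2**
Reactants: 3 methyl (2R)-3-(5-bromo-1H-indol-3-yl)-2-hydroxypropanoate; 2 methyl (2R)-oxirane-2-carboxylate
Product: 5 dimethyl (2R,2'R)-3,3'-(1H-indole-3,5-diyl)bis(2-hydroxypropanoate), via methyl (2S)-3-bromo-2-hydroxypropanoate 4 (not isolated)
Conditions: 2 (2.5 equiv), 4CzIPN (2 mol%), NiBr2(dme) (10 mol%), 4,4'-di-tert-butyl-2,2'-bipyridine (12 mol%), 2,6-lutidinium bromide (30 mol%), 2,6-lutidine (1.2 equiv), Hantzsch ester (1.5 equiv), DMA, 450 nm LEDs, 30 °C
Reagents that add atoms: none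
Why: Proposed new method: bromide-relay nickel/photoredox arylation of a glycidic ester, in which lutidinium bromide opens 2 at the unsubstituted CH2 to bromohydrin 4, photoreduced 4CzIPN (Hantzsch ester as terminal reductant) drives a bipyridine–nickel cycle where zerovalent nickel inserts into the C–Br bond of 3, the primary radical from 4 (bromine abstraction by monovalent nickel) is captured, and trivalent nickel reductively eliminates the C5–CH2 bond while the released HBr is recycled as ring-opening agent; the radical sits one carbon away from the carbinol carbon, so the (R) centre of 2 is carried through unchanged; closest known reaction types are nickel/halide co-catalysed reductive coupling of terminal epoxides with aryl halides and nickel/photoredox cross-electrophile coupling of alkyl bromides with aryl bromides, neither shown on a glycidic ester.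

**Step 3**
Reactants: 5 dimethyl (2R,2'R)-3,3'-(1H-indole-3,5-diyl)bis(2-hydroxypropanoate)
Product: 6 (2R,2'R)-1,1'-(1H-indole-3,5-diyl)bis(3-methylbutane-2,3-diol)
Conditions: MeMgBr (12 equiv), THF, 0 °C → rt; aq NH4Cl
Reagents that add atoms: methylmagnesium bromide, C[Mg]Br
Why: Double Grignard addition to each ester after deprotonation of N–H and O–H; the α-carbons carry magnesium alkoxides and do not enolise, so both (R) centres are retained.

**Step 4**
Reactants: 6 (2R,2'R)-1,1'-(1H-indole-3,5-diyl)bis(3-methylbutane-2,3-diol)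
Product: 7 (2R)-3-hydroxy-1-[3-[(2R)-3-hydroxy-3-methyl-2-(methylsulfonyloxy)butyl]-1H-indol-5-yl]-3-methylbutan-2-yl methanesulfonate
Conditions: MsCl (2.3 equiv), Et3N (3 equiv), CH2Cl2, −20 °C, 30 min; cold aq NaHCO3; crude used at once
Reagents that add atoms: methanesulfonyl chloride, CS(=O)(=O)Cl
Why: Selective sulfonylation of the two secondary hydroxyls (tertiary hydroxyls and the indole N–H are inert here); no bond to a stereocentre is broken, so both centres stay (R).

**Step 5**
Reactants: 7 (2R)-3-hydroxy-1-[3-[(2R)-3-hydroxy-3-methyl-2-(methylsulfonyloxy)butyl]-1H-indol-5-yl]-3-methylbutan-2-yl methanesulfonate; 8 oleic acid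
Product: 11 [(2S)-2-[5-[[(2S)-3,3-dimethyloxiran-2-yl]methyl]-1H-indol-3-yl]-3-hydroxy-3-methylbutyl] (9Z)-octadec-9-enoate (CNP0291182.1), via spirocyclopropane-indolenine mesylate 9 (not isolated), via rearranged oleate mono-mesylate 10 (not isolated)
Conditions: 8 (3 equiv), i-Pr2NEt (1.5 equiv), MeCN–THF (2:1), 50 °C; then DBU (5 equiv), 40 °C
Reagents that add atoms: none
Why: Anchimerically assisted substitution with 1,2-indolyl shift followed by intramolecular Williamson closure: indole C3 displaces the C3-chain mesylate with inversion to spirocyclopropane 9, oleate opens 9 at the unhindered CH2 (the other cyclopropane carbon is neopentylic and deactivated by its β-hydroxyl) so the indole stays on the former carbinol carbon, now (S), and DBU then lets the tertiary hydroxyl displace the C5-chain mesylate with inversion to the (S)-oxirane.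

**Compound list**
1 | 5-bromo-1H-indole | Brc1ccc2[nH]ccc2c1 | starting material
2 | methyl (2R)-oxirane-2-carboxylate (methyl (R)-glycidate) | COC(=O)[C@H]1CO1 | starting material
3 | methyl (2R)-3-(5-bromo-1H-indol-3-yl)-2-hydroxypropanoate | COC(=O)[C@H](O)Cc1c[nH]c2ccc(Br)cc12 | intermediate
4 | methyl (2S)-3-bromo-2-hydroxypropanoate (C2 geometry of 2 unchanged; descriptor switches by CIP priority) | COC(=O)[C@H](O)CBr | intermediate
5 | dimethyl (2R,2'R)-3,3'-(1H-indole-3,5-diyl)bis(2-hydroxypropanoate) | COC(=O)[C@H](O)Cc1ccc2[nH]cc(C[C@@H](O)C(=O)OC)c2c1 | intermediate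
6 | (2R,2'R)-1,1'-(1H-indole-3,5-diyl)bis(3-methylbutane-2,3-diol) | CC(C)(O)[C@H](O)Cc1ccc2[nH]cc(C[C@@H](O)C(C)(C)O)c2c1 | intermediate
7 | (2R)-3-hydroxy-1-[3-[(2R)-3-hydroxy-3-methyl-2-(methylsulfonyloxy)butyl]-1H-indol-5-yl]-3-methylbutan-2-yl methanesulfonate | CC(C)(O)[C@H](OS(C)(=O)=O)Cc1ccc2[nH]cc(C[C@@H](OS(C)(=O)=O)C(C)(C)O)c2c1 | intermediate
8 | oleic acid, (9Z)-octadec-9-enoic acid | CCCCCCCC/C=C\CCCCCCCC(=O)O | starting material
9 | (2R)-3-hydroxy-1-[(2R)-2-(2-hydroxypropan-2-yl)spiro[cyclopropane-1,3'-indol]-5'-yl]-3-methylbutan-2-yl methanesulfonate (spiro carbon unassigned, lost on ring opening) | CC(C)(O)[C@H](OS(C)(=O)=O)Cc1ccc2N=CC3(C[C@H]3C(C)(C)O)c2c1 | intermediate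
10 | [(2S)-3-hydroxy-2-[5-[(2R)-3-hydroxy-3-methyl-2-(methylsulfonyloxy)butyl]-1H-indol-3-yl]-3-methylbutyl] (9Z)-octadec-9-enoate | CCCCCCCC/C=C\CCCCCCCC(=O)OC[C@H](c1c[nH]c2ccc(C[C@@H](OS(C)(=O)=O)C(C)(C)O)cc12)C(C)(C)O | intermediate
11 | [(2S)-2-[5-[[(2S)-3,3-dimethyloxiran-2-yl]methyl]-1H-indol-3-yl]-3-hydroxy-3-methylbutyl] (9Z)-octadec-9-enoate | CCCCCCCC/C=C\CCCCCCCC(=O)OC[C@H](c1c[nH]c2ccc(C[C@@H]3OC3(C)C)cc12)C(C)(C)O | target

**Totals**
Total steps: 5. Longest linear sequence: 5.

**Steps most likely to fail**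

Step 2 (the proposed new step). The relay may stall if ring opening of 2 is slow, and protodebromination of 3 or loss of the β-hydroxyl from the alkyl–nickel species can compete. The fallback uses known chemistry, sets out from 3 (with 2 processed separately) and comes back at 5. Open 2 with MgBr2·OEt2 (Et2O, 0 °C) and isolate 4. Silylate it (TBSCl, imidazole, DMF) to methyl (2S)-3-bromo-2-[(tert-butyldimethylsilyl)oxy]propanoate F1. Couple F1 with 3 by the established silyl-radical nickel/iridium photoredox cross-electrophile coupling of alkyl bromides with aryl bromides (NiCl2(dme), 4,4'-di-tert-butyl-2,2'-bipyridine, Ir[dF(CF3)ppy]2(dtbbpy)PF6, (Me3Si)3SiH, Na2CO3, DME, blue LEDs) to give methyl (2R)-2-[(tert-butyldimethylsilyl)oxy]-3-[3-[(2R)-2-hydroxy-3-methoxy-3-oxopropyl]-1H-indol-5-yl]propanoate F2. Cleave the silyl ether (HF·pyridine, THF) to reach 5.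

Step 5. Oleate trapping of the spiro intermediate may be inefficient or partly misdirected, direct oxirane closure on the C3 chain would erode that centre, and DBU may close the C5-chain oxirane sluggishly in the presence of the ester. The fallback sets out from 7 and comes back at 11, and separates the rearrangement from the acylation. Solvolyse 7 in acetone–water (3:1) with NaHCO3 at 45 °C, so that water at high concentration traps the spiro intermediate at CH2 and gives (2R)-1-[3-[(2S)-1,3-dihydroxy-3-methylbutan-2-yl]-1H-indol-5-yl]-3-hydroxy-3-methylbutan-2-yl methanesulfonate F3. Close the oxirane with K2CO3 in MeOH (0 °C → rt) to give (2S)-2-[5-[[(2S)-3,3-dimethyloxiran-2-yl]methyl]-1H-indol-3-yl]-3-methylbutane-1,3-diol F4. Acylate only the primary hydroxyl with 8 (EDC·HCl, catalytic DMAP, CH2Cl2, 0 °C) to reach 11.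

Step 1. 5-Bromoindole is a weak nucleophile, and chloride from SnCl4 can open 2 to the chlorohydrin. The fallback sets out from 1 and comes back at 3, and makes the indole C3 the organometallic partner. Iodinate 1 (I2, KOH, DMF) to 5-bromo-3-iodo-1H-indole F5. Silylate nitrogen (NaH, TIPSCl, THF) to 5-bromo-3-iodo-1-(triisopropylsilyl)-1H-indole F6. Exchange the iodide selectively (i-PrMgCl·LiCl, THF, −40 °C) to [5-bromo-1-(triisopropylsilyl)-1H-indol-3-yl]magnesium chloride F7. Open 2 at CH2 under copper catalysis (CuI 10 mol%, −40 → −20 °C) to methyl (2R)-3-[5-bromo-1-(triisopropylsilyl)-1H-indol-3-yl]-2-hydroxypropanoate F8. Remove the silyl group (TBAF, AcOH, THF) to reach 3.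

**Further compounds**
F1 | step 2 | methyl (2S)-3-bromo-2-[(tert-butyldimethylsilyl)oxy]propanoate | COC(=O)[C@H](O[Si](C)(C)C(C)(C)C)CBr
F2 | step 2 | methyl (2R)-2-[(tert-butyldimethylsilyl)oxy]-3-[3-[(2R)-2-hydroxy-3-methoxy-3-oxopropyl]-1H-indol-5-yl]propanoate | COC(=O)[C@H](O[Si](C)(C)C(C)(C)C)Cc1ccc2[nH]cc(C[C@@H](O)C(=O)OC)c2c1
F3 | step 5 | (2R)-1-[3-[(2S)-1,3-dihydroxy-3-methylbutan-2-yl]-1H-indol-5-yl]-3-hydroxy-3-methylbutan-2-yl methanesulfonate | OC[C@H](c1c[nH]c2ccc(C[C@@H](OS(C)(=O)=O)C(C)(C)O)cc12)C(C)(C)O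
F4 | step 5 | (2S)-2-[5-[[(2S)-3,3-dimethyloxiran-2-yl]methyl]-1H-indol-3-yl]-3-methylbutane-1,3-diol | OC[C@H](c1c[nH]c2ccc(C[C@@H]3OC3(C)C)cc12)C(C)(C)O
F5 | step 1 | 5-bromo-3-iodo-1H-indole | Brc1ccc2[nH]cc(I)c2c1
F6 | step 1 | 5-bromo-3-iodo-1-(triisopropylsilyl)-1H-indole | CC(C)[Si](C(C)C)(C(C)C)n1cc(I)c2cc(Br)ccc21
F7 | step 1 | [5-bromo-1-(triisopropylsilyl)-1H-indol-3-yl]magnesium chloride | CC(C)[Si](C(C)C)(C(C)C)n1cc([Mg]Cl)c2cc(Br)ccc21
F8 | step 1 | methyl (2R)-3-[5-bromo-1-(triisopropylsilyl)-1H-indol-3-yl]-2-hydroxypropanoate | COC(=O)[C@H](O)Cc1cn([Si](C(C)C)(C(C)C)C(C)C)c2ccc(Br)cc12
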